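**Plan**

- Retrosynthesis: cut the C6 aryl ester, open the epoxide back to a threo diol, cut the C3=C4 enol ether of ring B into an ester carbonyl and a C4 vinyl group, then the C1–O ester bond, the C4a=C8a bond of ring A, and the chain bonds C8–C8a and C5–C4a.
- Forward: lactone 1 supplies C5–C8, ethynylsilane 5 adds C4a/C4, 2-bromoallyl alcohol 12 adds C8a/C1, and enyne metathesis closes ring A. Esterification then joins the threonine acid, a titanium alkylidene closes ring B, and the C8 ketone, epoxide and aryl ester follow.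
- Stereochemistry: C6 and C7 come untouched from 2-C-methyl-D-erythrono-1,4-lactone. C9 and C10 come from L-threonine, with retention on deamination and net retention in the orthoester/bromide/base epoxide closure. C8 is only a transient carbinol.
- Enabling feature: C3, the epoxide carbons C9 and C10 and the methyl group are the four carbons of L-threonine. C3 can therefore be carried as an α-alkoxy ester carbonyl, held six atoms from C4 by O2–C1–C8a=C4a of ring A.

Key step: step 15

Remark: 1 is taken as a purchasable saccharinic lactone; C8 is formed in step 8 as a mixture of epimers, written without a descriptor and carried unseparated because it becomes the ketone in step 17 (lactol 3 and orthoacetate 25 are likewise mixtures at their acetal carbons).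

**Route**

Step 1
Reactants: 1 2-C-methyl-D-erythrono-1,4-lactone
Product: 2 2,3-O-isopropylidene-2-C-methyl-D-erythrono-1,4-lactone
Conditions: Me2C(OMe)2, TsOH·H2O (cat.), acetone, rt
Reagents that add atoms: 2,2-dimethoxypropane, COC(C)(C)OC
Why: Acid-catalysed transketalisation of the cis-2,3-diol should give the cis-fused acetonide without touching either stereocentre.

Step 2
Reactants: 2 2,3-O-isopropylidene-2-C-methyl-D-erythrono-1,4-lactone
Product: 3 2,3-O-isopropylidene-2-C-methyl-D-erythrofuranose (lactol)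
Conditions: i-Bu2AlH, CH2Cl2, −78 °C; aq. KNaC4H4O6
Reagents that add atoms: none
Why: Low-temperature hydride reduction of a γ-lactone should stop at the tetrahedral aluminate and release the lactol on work-up.

Step 3
Reactants: 3 2,3-O-isopropylidene-2-C-methyl-D-erythrofuranose
Product: 4 [(4R,5S)-5-ethenyl-2,2,5-trimethyl-1,3-dioxolan-4-yl]methanol
Conditions: Ph3PCH3Br, KOt-Bu, THF, 0 °C to reflux
Reagents that add atoms: methyltriphenylphosphonium bromide, C[P+](c1ccccc1)(c1ccccc1)c1ccccc1.[Br-]
Why: Wittig methylenation of the open hydroxy-aldehyde form should free the C5 hydroxyl and mask C8 as a vinyl group, the quaternary α-carbon excluding epimerisation.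

Step 4
Reactants: 4 [(4R,5S)-5-ethenyl-2,2,5-trimethyl-1,3-dioxolan-4-yl]methanol; 5 ethynyltrimethylsilane
Product: 7 trimethyl{3-[(4R,5S)-5-ethenyl-2,2,5-trimethyl-1,3-dioxolan-4-yl]prop-1-yn-1-yl}silane, via primary triflate 6 (not isolated)
Conditions: Tf2O, 2,6-lutidine, CH2Cl2, −78 °C; then LiC≡CSiMe3 (from 5, n-BuLi, 3 equiv), THF–DMPU, −78 to −20 °C
Reagents that add atoms: trifluoromethanesulfonic anhydride, O=S(=O)(OS(=O)(=O)C(F)(F)F)C(F)(F)F (triflyl group of 6 only)
Why: SN2 alkynylation of a sugar-type primary triflate by a lithium acetylide in a dipolar medium should form the C5–C4a bond, with no stereocentre at the reacting carbon.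

Step 5
Reactants: 7 trimethyl{3-[(4R,5S)-5-ethenyl-2,2,5-trimethyl-1,3-dioxolan-4-yl]prop-1-yn-1-yl}silane
Product: 9 (3S,4R)-3-methylhept-1-en-6-yne-3,4-diol, via silylalkyne diol 8 (not isolated)
Conditions: AcOH–H2O (4:1), 45 °C; evaporate; then K2CO3, MeOH, rt
Reagents that add atoms: none
Why: Mild acetal hydrolysis followed by base-mediated protodesilylation of the alkyne should give the diol at a stage that carries no silyl ether, so that no silyl migration can occur.

Step 6
Reactants: 9 (3S,4R)-3-methylhept-1-en-6-yne-3,4-diol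
Product: 10 (3S,4R)-3,4-bis(tert-butyldimethylsilyloxy)-3-methylhept-1-en-6-yne
Conditions: TBSOTf, 2,6-lutidine, CH2Cl2, 0 °C to rt
Reagents that add atoms: tert-butyldimethylsilyl trifluoromethanesulfonate, CC(C)(C)[Si](C)(C)OS(=O)(=O)C(F)(F)F
Why: Silyl triflate silylation should cap both the secondary and the tertiary hydroxyl with fluoride-labile groups, so that the ring A diol can later be released without acid in the presence of the epoxide.

Step 7
Reactants: 10 (3S,4R)-3,4-bis(tert-butyldimethylsilyloxy)-3-methylhept-1-en-6-yne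
Product: 11 (2R,3R)-2,3-bis(tert-butyldimethylsilyloxy)-2-methylhex-5-ynal
Conditions: O3, CH2Cl2, −78 °C; then PPh3, −78 °C to rt
Reagents that add atoms: ozone, [O-][O+]=O
Why: Ozonolysis with reductive work-up should cleave the vinyl group much faster than the alkyne and unveil C8 as a non-enolisable aldehyde.

Step 8
Reactants: 11 (2R,3R)-2,3-bis(tert-butyldimethylsilyloxy)-2-methylhex-5-ynal; 12 2-bromoprop-2-en-1-ol
Product: 13 (4S,5R)-4,5-bis(tert-butyldimethylsilyloxy)-4-methyl-2-methylideneoct-7-yne-1,3-diol (C3 epimers)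
Conditions: 12 (3 equiv), t-BuLi (9 equiv), Et2O, −78 to 0 °C; then 11, −78 °C; aq. NH4Cl
Reagents that add atoms: none
Why: Bromine–lithium exchange on the lithium alkoxide of 12 gives a 2-lithioallyl alkoxide whose 1,2-addition to the aldehyde should form the C8–C8a bond; the excess reagent covers the acidic alkyne C–H and the new C8 centre is inconsequential.

Step 9
Reactants: 13 (4S,5R)-4,5-bis(tert-butyldimethylsilyloxy)-4-methyl-2-methylideneoct-7-yne-1,3-diol
Product: 14 [(4R,5S)-4,5-bis(tert-butyldimethylsilyloxy)-2-ethenyl-6-hydroxy-5-methylcyclohex-1-en-1-yl]methanol (C6 epimers; ring A diene diol)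
Conditions: (H2IMes)(PCy3)Cl2Ru=CHPh (second-generation Grubbs catalyst, 10 mol%), toluene (5 mM), 80 °C, Ar
Reagents that add atoms: none
Why: Ring-closing enyne metathesis of the 1,7-enyne in the six-membered exo mode should place the metal on the internal alkyne carbon and close onto the 1,1-disubstituted olefin, giving the C4a=C8a bond with the vinyl group on C4a.

Step 10
Reactants: 15 L-threonine
Product: 16 (2S,3R)-2,3-dihydroxybutanoic acid
Conditions: NaNO2, 1 M H2SO4, H2O, 0 °C to rt
Reagents that add atoms: water, O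
Why: Diazotisation of the α-amino acid proceeds through an α-lactone (two inversions at C2), so the hydroxyl should replace nitrogen with retention while C3 is untouched.

Step 11
Reactants: 16 (2S,3R)-2,3-dihydroxybutanoic acid
Product: 17 methyl (4S,5R)-2,2,5-trimethyl-1,3-dioxolane-4-carboxylate
Conditions: MeOH, Me2C(OMe)2, TsOH·H2O (cat.), reflux then rt
Reagents that add atoms: methanol, CO; 2,2-dimethoxypropane, COC(C)(C)OC
Why: Fischer esterification with concurrent acetalisation, the ketal reagent scavenging water, should give the trans-dioxolane ester.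

Step 12
Reactants: 17 methyl (4S,5R)-2,2,5-trimethyl-1,3-dioxolane-4-carboxylate
Product: 18 (4S,5R)-2,2,5-trimethyl-1,3-dioxolane-4-carboxylic acid
Conditions: LiOH, THF–H2O, 0 °C; then 1 M HCl to pH 3, 0 °C
Reagents that add atoms: lithium hydroxide, [Li+].[OH-]
Why: Cold saponification should give the acid, and the trans-dioxolane is the thermodynamically preferred isomer, so the α-centre is not at risk.

Step 13
Reactants: 14 ring A diene diol; 18 (4S,5R)-2,2,5-trimethyl-1,3-dioxolane-4-carboxylic acid
Product: 19 [(4R,5S)-4,5-bis(tert-butyldimethylsilyloxy)-2-ethenyl-6-hydroxy-5-methylcyclohex-1-en-1-yl]methyl (4S,5R)-2,2,5-trimethyl-1,3-dioxolane-4-carboxylate (C6 epimers)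
Conditions: EDC·HCl, DMAP (cat.), CH2Cl2, −20 to 0 °C
Reagents that add atoms: none
Why: Steglich-type carbodiimide esterification should select the primary allylic hydroxyl over the secondary C8 hydroxyl, which is flanked by a quaternary carbon.

Step 14
Reactants: 19 dienyl ester with free C8 hydroxyl
Product: 20 [(4R,5R)-4,5-bis(tert-butyldimethylsilyloxy)-2-ethenyl-5-methyl-6-(triethylsilyloxy)cyclohex-1-en-1-yl]methyl (4S,5R)-2,2,5-trimethyl-1,3-dioxolane-4-carboxylate (C6 epimers)
Conditions: TESOTf, 2,6-lutidine, CH2Cl2, −78 °C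
Reagents that add atoms: triethylsilyl trifluoromethanesulfonate, CC[Si](CC)(CC)OS(=O)(=O)C(F)(F)F
Why: Silyl triflate silylation should mask C8 with a group that can later be removed selectively beside the two tert-butyldimethylsilyl ethers.

Step 15
Reactants: 20 ring A dienyl ester (C8 triethylsilyl ether)
Product: 21 6,7-bis(tert-butyldimethylsilyloxy)-7-methyl-8-(triethylsilyloxy)-3-[(4S,5R)-2,2,5-trimethyl-1,3-dioxolan-4-yl]-5,6,7,8-tetrahydro-1H-isochromene (C6 and C7 as in 33; C8 epimers)
Conditions: TiCl4, TMEDA, Zn dust, PbCl2 (cat.), THF–CH2Cl2, rt; then 20, CH3CHBr2, 65 °C; aq. K2CO3 work-up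
Reagents that add atoms: none
Why: The reduced titanium ethylidene made from CH3CHBr2 (Takai–Utimoto reagent) should exchange by [2+2] cycloaddition and cycloreversion with the only unhindered olefin, the terminal vinyl group, releasing propene and leaving a titanium alkylidene on C4; this adds to the ester carbonyl and the oxatitanacyclobutane collapses to the C3=C4 enol ether and a titanium oxo species (ethylidenation of the ester first, then metathesis of that enol ether with the vinyl group, gives the same product). The closest known reaction type is the olefinic-ester cyclisation of alkenyl esters to six-membered cyclic enol ethers with this reagent, for which α-alkoxy esters are good substrates. Ring B closes as a six-membered ring by carbonyl–olefin metathesis, the C4a=C8a double bond of ring A holding the vinyl and acyloxymethyl arms cis. No stereocentre is formed, and the dioxolane centre next to the carbonyl is not exposed to base. The step needs chemoselectivity for the ester carbonyl and the terminal olefin: C8 is a silyl ether so no ketone competes, no other carbonyl is present, and the tetrasubstituted C4a=C8a bond is too hindered to enter metathesis.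

Step 16
Reactants: 21 tris-silylated isochromene
Product: 22 6,7-bis(tert-butyldimethylsilyloxy)-7-methyl-3-[(4S,5R)-2,2,5-trimethyl-1,3-dioxolan-4-yl]-5,6,7,8-tetrahydro-1H-isochromen-8-ol (C6 and C7 as in 33; C8 epimers)
Conditions: HF·pyridine, pyridine, THF, 0 °C
Reagents that add atoms: none
Why: Pyridine-buffered fluoride should cleave the secondary triethylsilyl ether much faster than the tert-butyldimethylsilyl ethers while keeping the medium mild enough for the dienol ether.

Step 17
Reactants: 22 C8 alcohol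
Product: 23 (6R,7R)-6,7-bis(tert-butyldimethylsilyloxy)-7-methyl-3-[(4S,5R)-2,2,5-trimethyl-1,3-dioxolan-4-yl]-6,7-dihydro-1H-isochromen-8(5H)-one
Conditions: Dess–Martin periodinane, pyridine, CH2Cl2, 0 °C to rt
Reagents that add atoms: none
Why: Dess–Martin oxidation of the allylic carbinol should give the dienone, erasing the C8 epimer mixture and turning the acid-labile dienol ether into a doubly vinylogous ester.

Step 18
Reactants: 23 dienone acetonide
Product: 24 (6R,7R)-6,7-bis(tert-butyldimethylsilyloxy)-3-[(1S,2R)-1,2-dihydroxypropyl]-7-methyl-6,7-dihydro-1H-isochromen-8(5H)-one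
Conditions: AcOH–H2O–THF (3:1:1), 40 °C
Reagents that add atoms: none
Why: Mild acid hydrolysis should open the strained trans-dioxolane while the hindered silyl ethers and the push–pull stabilised enol ether persist.

Step 19
Reactants: 24 side-chain diol
Product: 27 (6R,7R)-6,7-bis(tert-butyldimethylsilyloxy)-7-methyl-3-[(2S,3R)-3-methyloxiran-2-yl]-6,7-dihydro-1H-isochromen-8(5H)-one, via cyclic orthoacetate 25 (not isolated), via bromo acetate 26 (not isolated)
Conditions: MeC(OMe)3, PPTS (cat.), CH2Cl2, rt; evaporate; AcBr, CH2Cl2, 0 °C; evaporate; K2CO3, MeOH, 0 °C to rt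
Reagents that add atoms: trimethyl orthoacetate, COC(C)(OC)OC; acetyl bromide, CC(Br)=O
Why: In the Kolb–Sharpless one-pot sequence bromide opens the acetoxonium ion with inversion and the alkoxide freed by methanolysis displaces bromide with a second inversion at the same carbon, so the threo diol should give the trans epoxide with net retention at C9 and C10 whichever carbon is attacked (26 is drawn with bromide at C9).

Step 20
Reactants: 27 bis-silylated epoxide
Product: 28 (6R,7R)-6,7-dihydroxy-7-methyl-3-[(2S,3R)-3-methyloxiran-2-yl]-6,7-dihydro-1H-isochromen-8(5H)-one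
Conditions: Bu4NF, AcOH (1:1), THF, 0 °C to rt
Reagents that add atoms: none
Why: Acetic acid-buffered fluoride should remove both silyl ethers without acid or strong base, leaving the epoxide and the dienone intact.

Step 21
Reactants: 29 orsellinic acid
Product: 30 2,4-diacetoxy-6-methylbenzoic acid
Conditions: Ac2O, pyridine, 0 °C to rt; aq. work-up
Reagents that add atoms: acetic anhydride, CC(=O)OC(C)=O
Why: Acetylation of both phenols (the mixed anhydride at the carboxyl is hydrolysed on work-up) blocks self-acylation and stabilises the acid against decarboxylation.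

Step 22
Reactants: 30 2,4-diacetoxy-6-methylbenzoic acid
Product: 31 2,4-diacetoxy-6-methylbenzoyl chloride
Conditions: (COCl)2, DMF (cat.), CH2Cl2, 0 °C to rt
Reagents that add atoms: oxalyl chloride, O=C(Cl)C(Cl)=O
Why: Vilsmeier-type activation with oxalyl chloride and catalytic DMF should convert the hindered acid into its chloride under neutral conditions.

Step 23
Reactants: 28 epoxy keto-diol; 31 2,4-diacetoxy-6-methylbenzoyl chloride
Product: 32 (6R,7R)-7-hydroxy-7-methyl-3-[(2S,3R)-3-methyloxiran-2-yl]-8-oxo-5,6,7,8-tetrahydro-1H-isochromen-6-yl 2,4-diacetoxy-6-methylbenzoate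
Conditions: DMAP, Et3N, CH2Cl2, 0 °C
Reagents that add atoms: none
Why: DMAP-catalysed acyl transfer should esterify the secondary C6 hydroxyl in preference to the tertiary α-keto hydroxyl at C7, with retention at C6 because only the O–H bond reacts.

Step 24
Reactants: 32 diacetate ester
Product: 33 CNP0323247.1, (6R,7R)-7-hydroxy-7-methyl-3-[(2S,3R)-3-methyloxiran-2-yl]-8-oxo-5,6,7,8-tetrahydro-1H-isochromen-6-yl 2,4-dihydroxy-6-methylbenzoate
Conditions: NH4OAc, MeOH–H2O (4:1), rt
Reagents that add atoms: none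
Why: Ammonium acetate-mediated solvolysis should cleave aryl acetates selectively under near-neutral conditions, sparing the hindered alkyl benzoate, the epoxide and the base-sensitive β-acyloxy dienone.

**Compound list**

1 | 2-C-methyl-D-erythrono-1,4-lactone, (3R,4R)-3,4-dihydroxy-3-methyloxolan-2-one | C[C@]1(O)C(=O)OC[C@H]1O | starting material
2 | 2,3-O-isopropylidene-2-C-methyl-D-erythrono-1,4-lactone (3aR,6aR) | C[C@@]12OC(C)(C)O[C@@H]1COC2=O | intermediate
3 | 2,3-O-isopropylidene-2-C-methyl-D-erythrofuranose (anomers) | C[C@@]12OC(C)(C)O[C@@H]1COC2O | intermediate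
4 | [(4R,5S)-5-ethenyl-2,2,5-trimethyl-1,3-dioxolan-4-yl]methanol | C=C[C@]1(C)OC(C)(C)O[C@@H]1CO | intermediate
5 | ethynyltrimethylsilane | C#C[Si](C)(C)C | starting material
6 | [(4R,5S)-5-ethenyl-2,2,5-trimethyl-1,3-dioxolan-4-yl]methyl trifluoromethanesulfonate | C=C[C@]1(C)OC(C)(C)O[C@@H]1COS(=O)(=O)C(F)(F)F | intermediate (not isolated)
7 | trimethyl{3-[(4R,5S)-5-ethenyl-2,2,5-trimethyl-1,3-dioxolan-4-yl]prop-1-yn-1-yl}silane | C=C[C@]1(C)OC(C)(C)O[C@@H]1CC#C[Si](C)(C)C | intermediate
8 | (3S,4R)-3-methyl-7-(trimethylsilyl)hept-1-en-6-yne-3,4-diol | C=C[C@](C)(O)[C@H](O)CC#C[Si](C)(C)C | intermediate (not isolated)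
9 | (3S,4R)-3-methylhept-1-en-6-yne-3,4-diol | C=C[C@](C)(O)[C@H](O)CC#C | intermediate
10 | (3S,4R)-3,4-bis(tert-butyldimethylsilyloxy)-3-methylhept-1-en-6-yne | C=C[C@](C)(O[Si](C)(C)C(C)(C)C)[C@H](O[Si](C)(C)C(C)(C)C)CC#C | intermediate
11 | (2R,3R)-2,3-bis(tert-butyldimethylsilyloxy)-2-methylhex-5-ynal | O=C[C@](C)(O[Si](C)(C)C(C)(C)C)[C@H](O[Si](C)(C)C(C)(C)C)CC#C | intermediate
12 | 2-bromoprop-2-en-1-ol | C=C(Br)CO | starting material
13 | (4S,5R)-4,5-bis(tert-butyldimethylsilyloxy)-4-methyl-2-methylideneoct-7-yne-1,3-diol (C3 epimers) | C=C(CO)C(O)[C@](C)(O[Si](C)(C)C(C)(C)C)[C@H](O[Si](C)(C)C(C)(C)C)CC#C | intermediate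
14 | [(4R,5S)-4,5-bis(tert-butyldimethylsilyloxy)-2-ethenyl-6-hydroxy-5-methylcyclohex-1-en-1-yl]methanol (C6 epimers) | C=CC1=C(CO)C(O)[C@](C)(O[Si](C)(C)C(C)(C)C)[C@H](O[Si](C)(C)C(C)(C)C)C1 | intermediate
15 | L-threonine | C[C@@H](O)[C@H](N)C(=O)O | starting material
16 | (2S,3R)-2,3-dihydroxybutanoic acid | C[C@@H](O)[C@H](O)C(=O)O | intermediate
17 | methyl (4S,5R)-2,2,5-trimethyl-1,3-dioxolane-4-carboxylate | COC(=O)[C@H]1OC(C)(C)O[C@@H]1C | intermediate
18 | (4S,5R)-2,2,5-trimethyl-1,3-dioxolane-4-carboxylic acid | OC(=O)[C@H]1OC(C)(C)O[C@@H]1C | intermediate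
19 | ring A dienyl ester with free C8 hydroxyl (cyclohexene 4R,5S; C6 epimers) | C=CC1=C(COC(=O)[C@H]2OC(C)(C)O[C@@H]2C)C(O)[C@](C)(O[Si](C)(C)C(C)(C)C)[C@H](O[Si](C)(C)C(C)(C)C)C1 | intermediate
20 | ring A dienyl ester, C8 triethylsilyl ether (cyclohexene 4R,5R; C6 epimers) | C=CC1=C(COC(=O)[C@H]2OC(C)(C)O[C@@H]2C)C(O[Si](CC)(CC)CC)[C@](C)(O[Si](C)(C)C(C)(C)C)[C@H](O[Si](C)(C)C(C)(C)C)C1 | intermediate (key-step precursor)
21 | 6,7-bis(tert-butyldimethylsilyloxy)-7-methyl-8-(triethylsilyloxy)-3-[(4S,5R)-2,2,5-trimethyl-1,3-dioxolan-4-yl]-5,6,7,8-tetrahydro-1H-isochromene (C8 epimers) | CC(C)(C)[Si](C)(C)O[C@@H]1CC2=C(COC([C@H]3OC(C)(C)O[C@@H]3C)=C2)C(O[Si](CC)(CC)CC)[C@]1(C)O[Si](C)(C)C(C)(C)C | intermediate (key-step product)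
22 | 6,7-bis(tert-butyldimethylsilyloxy)-7-methyl-3-[(4S,5R)-2,2,5-trimethyl-1,3-dioxolan-4-yl]-5,6,7,8-tetrahydro-1H-isochromen-8-ol (C8 epimers) | CC(C)(C)[Si](C)(C)O[C@@H]1CC2=C(COC([C@H]3OC(C)(C)O[C@@H]3C)=C2)C(O)[C@]1(C)O[Si](C)(C)C(C)(C)C | intermediate
23 | (6R,7R)-6,7-bis(tert-butyldimethylsilyloxy)-7-methyl-3-[(4S,5R)-2,2,5-trimethyl-1,3-dioxolan-4-yl]-6,7-dihydro-1H-isochromen-8(5H)-one | CC(C)(C)[Si](C)(C)O[C@@H]1CC2=C(COC([C@H]3OC(C)(C)O[C@@H]3C)=C2)C(=O)[C@]1(C)O[Si](C)(C)C(C)(C)C | intermediate
24 | (6R,7R)-6,7-bis(tert-butyldimethylsilyloxy)-3-[(1S,2R)-1,2-dihydroxypropyl]-7-methyl-6,7-dihydro-1H-isochromen-8(5H)-one | CC(C)(C)[Si](C)(C)O[C@@H]1CC2=C(COC([C@@H](O)[C@@H](C)O)=C2)C(=O)[C@]1(C)O[Si](C)(C)C(C)(C)C | intermediate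
25 | cyclic orthoacetate of 24, 3-[(4S,5R)-2-methoxy-2,5-dimethyl-1,3-dioxolan-4-yl] compound (C2 of the dioxolane mixed) | CC(C)(C)[Si](C)(C)O[C@@H]1CC2=C(COC([C@H]3OC(C)(OC)O[C@@H]3C)=C2)C(=O)[C@]1(C)O[Si](C)(C)C(C)(C)C | intermediate (not isolated)
26 | bromo acetate, 3-[(1R,2R)-2-acetoxy-1-bromopropyl] compound | CC(C)(C)[Si](C)(C)O[C@@H]1CC2=C(COC([C@H](Br)[C@@H](C)OC(C)=O)=C2)C(=O)[C@]1(C)O[Si](C)(C)C(C)(C)C | intermediate (not isolated)
27 | (6R,7R)-6,7-bis(tert-butyldimethylsilyloxy)-7-methyl-3-[(2S,3R)-3-methyloxiran-2-yl]-6,7-dihydro-1H-isochromen-8(5H)-one | CC(C)(C)[Si](C)(C)O[C@@H]1CC2=C(COC([C@H]3O[C@@H]3C)=C2)C(=O)[C@]1(C)O[Si](C)(C)C(C)(C)C | intermediate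
28 | (6R,7R)-6,7-dihydroxy-7-methyl-3-[(2S,3R)-3-methyloxiran-2-yl]-6,7-dihydro-1H-isochromen-8(5H)-one | O[C@@H]1CC2=C(COC([C@H]3O[C@@H]3C)=C2)C(=O)[C@]1(C)O | intermediate
29 | orsellinic acid (2,4-dihydroxy-6-methylbenzoic acid) | Cc1cc(O)cc(O)c1C(=O)O | starting material
30 | 2,4-diacetoxy-6-methylbenzoic acid | CC(=O)Oc1cc(C)c(C(=O)O)c(OC(C)=O)c1 | intermediate
31 | 2,4-diacetoxy-6-methylbenzoyl chloride | CC(=O)Oc1cc(C)c(C(Cl)=O)c(OC(C)=O)c1 | intermediate
32 | (6R,7R)-7-hydroxy-7-methyl-3-[(2S,3R)-3-methyloxiran-2-yl]-8-oxo-5,6,7,8-tetrahydro-1H-isochromen-6-yl 2,4-diacetoxy-6-methylbenzoate | CC(=O)Oc1cc(C)c(C(=O)O[C@@H]2CC3=C(COC([C@H]4O[C@@H]4C)=C3)C(=O)[C@]2(C)O)c(OC(C)=O)c1 | intermediate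
33 | CNP0323247.1, (6R,7R)-7-hydroxy-7-methyl-3-[(2S,3R)-3-methyloxiran-2-yl]-8-oxo-5,6,7,8-tetrahydro-1H-isochromen-6-yl 2,4-dihydroxy-6-methylbenzoate | Cc1cc(O)cc(O)c1C(=O)O[C@@H]1CC2=C(COC([C@H]3O[C@@H]3C)=C2)C(=O)[C@]1(C)O | target

**Totals**

Total step count: 24.
Longest linear sequence: 19 steps (from 1: steps 1–9, 13–20, 23 and 24).

**Steps most likely to fail**

Step 15. The titanium alkylidene may stop after ethylidenating the ester, so that the acyclic enol ether does not cyclise, or it may be consumed in unproductive exchange with the conjugated diene. In that case the two events are separated. Setting out from 20, methylenation of the ester carbonyl with Cp2TiMe2 (toluene, 75 °C) should give the methylidene enol ether F1. Ring-closing metathesis of F1 with (H2IMes)(PCy3)Cl2Ru=CHPh (benzene, 60 °C) then closes the same C3=C4 bond with loss of ethene, and the route is rejoined at 21.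

Step 9. Ring closure onto the hindered 1,1-disubstituted olefin is slow, so the ruthenium carbene may divert to the seven-membered endo mode or to alkyne oligomerisation. The fallback replaces metathesis by a π-acid skeletal reorganisation, which proceeds through a cyclopropyl metal carbene and can only give the exo 1-vinylcyclohexene. Setting out from 13, selective esterification of the primary hydroxyl with 18 (EDC·HCl, DMAP) gives the enyne ester F2, and silylation with TESOTf gives the enyne ester triethylsilyl ether F3. Treatment of F3 with [(2-biphenylyl)(t-Bu)2PAu(NCCH3)]SbF6 in CH2Cl2 should rearrange the 1,7-enyne directly to the dienyl ester, rejoining the route at 20.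

Step 23. Acyl transfer from the doubly ortho-substituted aroyl chloride to the hindered C6 hydroxyl may be slow enough that amine-promoted β-elimination across C5–C6 of the product or epoxide opening competes. The fallback activates the nucleophile instead of the acyl donor. Setting out from 28, Bu2Sn(OMe)2 (toluene, rt, methanol removed under vacuum) should give the dibutylstannylene acetal F4 of the cis-diol. F4 is then acylated at the secondary oxygen by 31 in CH2Cl2 without any amine base, and aqueous work-up returns the route at 32.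

**Further compounds**

F1 | step 15 | methylidene enol ether of 20 (ester C=O replaced by C=CH2) | C=CC1=C(COC(=C)[C@H]2OC(C)(C)O[C@@H]2C)C(O[Si](CC)(CC)CC)[C@](C)(O[Si](C)(C)C(C)(C)C)[C@H](O[Si](C)(C)C(C)(C)C)C1
F2 | step 9 | enyne ester, primary ester of 13 with 18 (free C3 hydroxyl, epimers) | C=C(COC(=O)[C@H]1OC(C)(C)O[C@@H]1C)C(O)[C@](C)(O[Si](C)(C)C(C)(C)C)[C@H](O[Si](C)(C)C(C)(C)C)CC#C
F3 | step 9 | enyne ester triethylsilyl ether (acyclic isomer of 20) | C=C(COC(=O)[C@H]1OC(C)(C)O[C@@H]1C)C(O[Si](CC)(CC)CC)[C@](C)(O[Si](C)(C)C(C)(C)C)[C@H](O[Si](C)(C)C(C)(C)C)CC#C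
F4 | step 23 | 6,7-O-dibutylstannylene acetal of 28 | CCCC[Sn]1(CCCC)O[C@@H]2CC3=C(COC([C@H]4O[C@@H]4C)=C3)C(=O)[C@]2(C)O1
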